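**Retrosynthetic overview**

Numbering: decalin carbons C1–C10 as in a eudesmane. C1 carries the benzylic carbon C9', C4 carries the methyl C15 and OH, C7 carries the carbinol carbon C11, C10 carries the angular methyl C14.
Late stage: tri-O-demethylation, ArBr2 to Ar(CHO)2, arene bromination, hydrogenation of a C6=C7 bond (sets C7), Wolff–Kishner reduction of an angular formyl group to C14.
Key disconnection: ring B (C5–C6–C7–C8–C9–C10) is opened across C8–C9 and C5–C10 by a retro-Diels–Alder reaction, after a C6=C7 double bond is written in and C14 is raised to CHO. The enabling feature is that the quaternary ring-fusion carbon C10 bears a one-carbon substituent (C14) that can act as the carbonyl of a 2-substituted acrolein (C9=C10–C14HO), while C10 and C5 are joined by the four-carbon chain C1–C4. One intramolecular cycloaddition therefore closes ring B and, through the tether, ring A.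
Acyclic triene–enal: C6–C7 by a Heck reaction, C1–C10 by Zweifel olefination of a C1 boronic ester, C1–C9' and C9'–aryl by two reagent-controlled lithiation–borylations; (R)-linalool supplies C1–C6 and C15 with the C4 stereocentre.
Ring order: the arene is bought; rings A and B are formed together in step 14; no other ring is made.

Key step: step 14

Remark: both tertiary triethylsilyl ethers are assumed to be cleaved by the hot KOH/diethylene glycol of step 15; locants C1–C15 and C9' in names refer to the numbering above, and descriptors are CIP descriptors of the compound named.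

**Route**

Step 1
Reactants: 1 (R)-linalool
Product: 2 (3R)-3,7-dimethyl-3-(triethylsilyloxy)octa-1,6-diene
Conditions: TESOTf, 2,6-lutidine, CH2Cl2, −78 → 0 °C
Reagents that add atoms: triethylsilyl trifluoromethanesulfonate, CC[Si](CC)(CC)OS(=O)(=O)C(F)(F)F
Why: Triflate-mediated silyl ether formation is needed for the hindered tertiary allylic alcohol and masks the C4 hydroxyl, whose configuration comes unchanged from the chiral pool, against the organolithium reagents used later.

Step 2
Reactants: 2 (3R)-3,7-dimethyl-3-(triethylsilyloxy)octa-1,6-diene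
Product: 4 (4R)-4-methyl-4-(triethylsilyloxy)hex-5-en-1-ol, via aldehyde 3 (not isolated)
Conditions: O3, CH2Cl2–MeOH, trace pyridine, Sudan Red 7B as endpoint indicator, −78 °C; then NaBH4, −78 °C → rt
Reagents that add atoms: ozone, [O-][O+]=O
Why: Ozonolysis with reductive NaBH4 work-up is selective for the electron-rich trisubstituted alkene over the vinyl group, which is deactivated by the allylic silyloxy-bearing quaternary carbon, and delivers the primary alcohol whose carbinol carbon becomes C1.

Step 3
Reactants: 4 (4R)-4-methyl-4-(triethylsilyloxy)hex-5-en-1-ol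
Product: 5 (4R)-4-methyl-4-(triethylsilyloxy)hex-5-en-1-yl N,N-diisopropylcarbamate
Conditions: i-Pr2NCOCl, Et3N, CH2Cl2, reflux
Reagents that add atoms: N,N-diisopropylcarbamoyl chloride, CC(C)N(C(C)C)C(Cl)=O
Why: O-Carbamoylation of the primary alcohol installs the group that directs α-lithiation and later serves as the leaving group of the 1,2-metallate rearrangement.

Step 4
Reactants: 6 1,3,5-trimethoxybenzene
Product: 8 4,4,5,5-tetramethyl-2-(2,4,6-trimethoxyphenyl)-1,3,2-dioxaborolane, via aryllithium 7 (not isolated)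
Conditions: n-BuLi, THF, 0 °C → rt; then i-PrOBpin, −78 °C → rt; aq. NH4Cl
Reagents that add atoms: 2-isopropoxy-4,4,5,5-tetramethyl-1,3,2-dioxaborolane, CC(C)OB1OC(C)(C)C(C)(C)O1
Why: Directed ortho-lithiation between two methoxy groups followed by borylation with the isopropoxyboronate gives the aryl pinacol boronic ester (arene lithiation–borylation).

Step 5
Reactants: 9 3-methylbutan-1-ol
Product: 10 3-methylbutyl N,N-diisopropylcarbamate
Conditions: i-Pr2NCOCl, Et3N, CH2Cl2, reflux
Reagents that add atoms: N,N-diisopropylcarbamoyl chloride, CC(C)N(C(C)C)C(Cl)=O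
Why: O-Carbamoylation gives the carbamate needed for sparteine-mediated α-lithiation.

Step 6
Reactants: 10 3-methylbutyl N,N-diisopropylcarbamate; 8 4,4,5,5-tetramethyl-2-(2,4,6-trimethoxyphenyl)-1,3,2-dioxaborolane
Product: 13 4,4,5,5-tetramethyl-2-[(1R)-3-methyl-1-(2,4,6-trimethoxyphenyl)butyl]-1,3,2-dioxaborolane, via lithiated carbamate 11 (not isolated), via boronate complex 12 (not isolated)
Conditions: s-BuLi, (−)-sparteine, Et2O, −78 °C, 5 h; then 8, −78 °C; then reflux
Reagents that add atoms: none
Why: Sparteine-mediated asymmetric α-deprotonation removes the pro-S hydrogen, the boronic ester captures the carbenoid with retention and the electron-rich aryl group then migrates from boron to carbon with inversion (lithiation–borylation, stereospecific 1,2-metallate rearrangement), which sets C9' under reagent control.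

Step 7
Reactants: 5 (4R)-4-methyl-4-(triethylsilyloxy)hex-5-en-1-yl N,N-diisopropylcarbamate; 13 4,4,5,5-tetramethyl-2-[(1R)-3-methyl-1-(2,4,6-trimethoxyphenyl)butyl]-1,3,2-dioxaborolane
Product: 16 2-[(3R,6S,7S)-3,9-dimethyl-3-(triethylsilyloxy)-7-(2,4,6-trimethoxyphenyl)dec-1-en-6-yl]-4,4,5,5-tetramethyl-1,3,2-dioxaborolane, via lithiated carbamate 14 (not isolated), via boronate complex 15 (not isolated)
Conditions: s-BuLi, (+)-sparteine, Et2O, −78 °C, 5 h; then 13, −78 °C; then MgBr2·OEt2, MeOH, −78 → 40 °C
Reagents that add atoms: none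
Why: The same lithiation–borylation with the enantiomeric diamine sets C1 under reagent control while the benzylic group migrates with retention at C9', MgBr2/MeOH accelerating the 1,2-shift of the hindered boronate complex.

Step 8
Reactants: 17 3,3-diethoxyprop-1-ene (acrolein diethyl acetal)
Product: 19 2-bromo-3,3-diethoxyprop-1-ene, via dibromide 18 (not isolated)
Conditions: Br2, CH2Cl2, −20 °C; then t-BuOK (1 equiv), THF, 0 °C
Reagents that add atoms: bromine, BrBr
Why: Bromine addition to the alkene followed by E2 loss of HBr through the more acidic C2–H (bromination–dehydrobromination) gives the 2-bromoalkene.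

Step 9
Reactants: 19 2-bromo-3,3-diethoxyprop-1-ene; 16 2-[(3R,6S,7S)-3,9-dimethyl-3-(triethylsilyloxy)-7-(2,4,6-trimethoxyphenyl)dec-1-en-6-yl]-4,4,5,5-tetramethyl-1,3,2-dioxaborolane
Product: 22 (3R,6S,7S)-6-(3,3-diethoxyprop-1-en-2-yl)-3,9-dimethyl-7-(2,4,6-trimethoxyphenyl)-3-(triethylsilyloxy)dec-1-ene, via alkenyllithium 20 (not isolated), via alkenylboronate complex 21 (not isolated)
Conditions: 19, t-BuLi (2 equiv), Et2O, −78 °C; then 16, THF, −78 → 0 °C; then I2, MeOH–THF, −78 °C; then NaOMe, MeOH, −78 °C → rt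
Reagents that add atoms: none
Why: Bromine–lithium exchange gives the alkenyllithium, which adds to boron, and iodine then triggers a stereoretentive 1,2-migration of C1 followed by methoxide-induced anti elimination of the β-iodoboronic ester (Zweifel olefination), so that C1–C10 is formed with retention at C1.

Step 10
Reactants: 23 3-hydroxy-3-methylbutan-2-one
Product: 24 3-methyl-3-(triethylsilyloxy)butan-2-one
Conditions: TESOTf, 2,6-lutidine, CH2Cl2, −78 → 0 °C
Reagents that add atoms: triethylsilyl trifluoromethanesulfonate, CC[Si](CC)(CC)OS(=O)(=O)C(F)(F)F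
Why: Silyl ether formation protects the tertiary hydroxyl (the future C11–OH) before enolization.

Step 11
Reactants: 24 3-methyl-3-(triethylsilyloxy)butan-2-one
Product: 26 3-methyl-3-(triethylsilyloxy)but-1-en-2-yl trifluoromethanesulfonate, via lithium enolate 25 (not isolated)
Conditions: LDA, THF, −78 °C; then PhNTf2, −78 → 0 °C; aq. NH4Cl
Reagents that add atoms: N-phenylbis(trifluoromethanesulfonimide), O=S(=O)(N(c1ccccc1)S(=O)(=O)C(F)(F)F)C(F)(F)F
Why: The ketone can enolize only toward its methyl group, and O-sulfonylation of the lithium enolate gives the 1,1-disubstituted enol triflate (enol triflate formation).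

Step 12
Reactants: 22 (3R,6S,7S)-6-(3,3-diethoxyprop-1-en-2-yl)-3,9-dimethyl-7-(2,4,6-trimethoxyphenyl)-3-(triethylsilyloxy)dec-1-ene; 26 3-methyl-3-(triethylsilyloxy)but-1-en-2-yl trifluoromethanesulfonate
Product: 27 (3E,5R,8S,9S)-8-(3,3-diethoxyprop-1-en-2-yl)-5,11-dimethyl-5-(triethylsilyloxy)-2-[2-(triethylsilyloxy)propan-2-yl]-9-(2,4,6-trimethoxyphenyl)dodeca-1,3-diene
Conditions: Pd(OAc)2 (10 mol %), PPh3, LiCl, Et3N, DMF, 70 °C
Reagents that add atoms: none
Why: Mizoroki–Heck reaction: the alkenyl triflate adds oxidatively to zerovalent palladium, insertion occurs at the unhindered terminus of the monosubstituted vinyl group (the 1,1-disubstituted alkene is inert) and, as C4 bears no hydrogen, β-hydride elimination can only give the conjugated (E)-diene.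

Step 13
Reactants: 27 diene acetal (name as in step 12)
Product: 28 (3S,6R,7E)-6,10-dimethyl-2,9-dimethylidene-3-[(1S)-3-methyl-1-(2,4,6-trimethoxyphenyl)butyl]-6,10-bis(triethylsilyloxy)undec-7-enal
Conditions: PPTS (cat.), acetone–H2O, rt
Reagents that add atoms: water, O
Why: Mild acid-catalysed hydrolysis of the allylic diethyl acetal (acetal hydrolysis) frees the 2-substituted acrolein at room temperature without touching the tertiary silyl ethers.

Step 14
Reactants: 28 triene–enal (name as in step 13)
Product: 29 trans-fused Diels–Alder adduct, (1S,4R,5R,10R,9'S): decalin with a C6=C7 double bond, 10β-formyl, 5α-H, 4β-methyl/4α-triethylsilyloxy, 1β-[(1S)-3-methyl-1-(2,4,6-trimethoxyphenyl)butyl] and 7-[2-(triethylsilyloxy)propan-2-yl]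
Conditions: Me2AlCl (1.5 equiv), CH2Cl2, −78 → −30 °C; aq. Rochelle salt
Reagents that add atoms: none
Why: Me2AlCl binds the formyl oxygen and lowers the LUMO of the 2-substituted acrolein, which undergoes a concerted but asynchronous normal-demand [4+2] cycloaddition with the tethered (E)-2-substituted diene, the C8–C9 bond (largest diene coefficient at C8, enal β-carbon C9) running ahead of C5–C10; the closest known reaction type is the Lewis acid-promoted type 1 intramolecular Diels–Alder reaction of 1,7,9-decatrienes with an activated dienophile. Ring B (C5–C6–C7–C8–C9–C10) closes as the cyclohexene of the cycloaddition through both new bonds, and ring A (C1–C2–C3–C4–C5–C10) closes as the tether ring through C5–C10 in a chair-like arrangement. The trans ring fusion (5α-H, 10β-CHO) follows from the endo orientation of the Lewis acid-bound formyl group, which places the tether exo, and the absolute sense at C5 and C10 is set by C1, because allylic 1,3-strain keeps C1–H in the plane of C10=C9 and the large CH(Ar)(i-Bu) group anti to the forming C5–C10 bond, that is equatorial on the nascent ring A. The step needs regio-, endo- and π-facial selectivity: regiochemistry is fixed by the four-carbon tether and is electronically matched (1,4-relation of the C7 substituent and CHO), endo selectivity comes from Lewis acid complexation, and facial selectivity from the C1 stereocentre, the C4 centre (methyl axial, OTES equatorial in this chair) being tolerated because the C5–C10 bond is still long in the transition state. Me2AlCl is chosen because it scavenges protons and should be mild enough at low temperature to leave the two tertiary allylic silyl ethers un-ionized.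

Step 15
Reactants: 29 Diels–Alder adduct (as in step 14)
Product: 31 (1S,4R,5R,10S,9'S)-diol alkene: decalin with a C6=C7 double bond, 10β-methyl, 5α-H, 4α-OH/4β-methyl, 7-(2-hydroxypropan-2-yl) and 1β-[(1S)-3-methyl-1-(2,4,6-trimethoxyphenyl)butyl], via hydrazone 30 (not isolated)
Conditions: N2H4·H2O, KOH, diethylene glycol, 130 °C, then 200 °C
Reagents that add atoms: none
Why: Wolff–Kishner reduction (Huang–Minlon procedure): the hydrazone of the neopentyl aldehyde loses N2 under hot base to give the angular methyl group C14 without touching the quaternary centre, and the hot KOH/glycol medium also cleaves both triethylsilyl ethers.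

Step 16
Reactants: 31 diol alkene (as in step 15)
Product: 32 (1S,4R,5R,7R,10S,9'S)-saturated diol: trans-decalin with 10β-methyl, 5α-H, 4α-OH/4β-methyl, 7β-(2-hydroxypropan-2-yl) and 1β-[(1S)-3-methyl-1-(2,4,6-trimethoxyphenyl)butyl]
Conditions: H2 (3 atm), PtO2, EtOAc, rt
Reagents that add atoms: none
Why: Heterogeneous catalytic hydrogenation adds H2 syn to the α face of the C6=C7 bond, opposite the two axial β-methyl groups (C14 and C15) that flank C6, so that H-7 is α and the hydroxyisopropyl group is β and equatorial.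

Step 17
Reactants: 32 saturated diol (as in step 16)
Product: 33 the 3,5-dibromo-2,4,6-trimethoxyphenyl analogue of 32
Conditions: NBS (2.1 equiv), MeCN, 0 °C, dark
Reagents that add atoms: N-bromosuccinimide, O=C1CCC(=O)N1Br
Why: Electrophilic aromatic bromination takes the only two free positions of the strongly activated trimethoxyarene, each ortho or para to all three methoxy groups.

Step 18
Reactants: 33 dibromide (as in step 17)
Product: 35 the 3,5-diformyl-2,4,6-trimethoxyphenyl analogue of 32, via tetralithio species 34 (not isolated)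
Conditions: MeLi (2.1 equiv), THF, −78 °C; t-BuLi (4.2 equiv), −78 °C; DMF (excess), −78 → 0 °C; aq. NH4Cl
Reagents that add atoms: N,N-dimethylformamide, CN(C)C=O
Why: After deprotonation of the two tertiary alcohols, double bromine–lithium exchange gives a bis-aryllithium flanked by chelating methoxy groups, and formylation with DMF installs both aldehydes (halogen–metal exchange/formylation).

Step 19
Reactants: 35 tri-O-methyl ether of the target
Product: 36 target
Conditions: NaSEt (excess), DMF, 110 °C; then cold 1 M HCl to pH 3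
Reagents that add atoms: none
Why: Thiolate SN2 demethylation of the three aryl methyl ethers, each activated by ortho- and para-formyl groups, works under basic conditions that spare the two acid-sensitive tertiary alcohols (nucleophilic O-demethylation).

**Compound list**

1 | (R)-linalool | CC(C)=CCC[C@@](C)(O)C=C | starting material
2 | (3R)-3,7-dimethyl-3-(triethylsilyloxy)octa-1,6-diene | CC(C)=CCC[C@@](C)(O[Si](CC)(CC)CC)C=C | intermediate
3 | (4R)-4-methyl-4-(triethylsilyloxy)hex-5-enal | O=CCC[C@@](C)(O[Si](CC)(CC)CC)C=C | intermediate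
4 | (4R)-4-methyl-4-(triethylsilyloxy)hex-5-en-1-ol | OCCC[C@@](C)(O[Si](CC)(CC)CC)C=C | intermediate
5 | (4R)-4-methyl-4-(triethylsilyloxy)hex-5-en-1-yl N,N-diisopropylcarbamate | CC(C)N(C(C)C)C(=O)OCCC[C@@](C)(O[Si](CC)(CC)CC)C=C | intermediate
6 | 1,3,5-trimethoxybenzene | COc1cc(OC)cc(OC)c1 | starting material
7 | 2,4,6-trimethoxyphenyllithium | COc1cc(OC)c([Li])c(OC)c1 | intermediate
8 | 4,4,5,5-tetramethyl-2-(2,4,6-trimethoxyphenyl)-1,3,2-dioxaborolane | COc1cc(OC)c(B2OC(C)(C)C(C)(C)O2)c(OC)c1 | intermediate
9 | 3-methylbutan-1-ol | CC(C)CCO | starting material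
10 | 3-methylbutyl N,N-diisopropylcarbamate | CC(C)CCOC(=O)N(C(C)C)C(C)C | intermediate
11 | (1S)-1-lithio-3-methylbutyl N,N-diisopropylcarbamate (sparteine-bound) | CC(C)C[C@H]([Li])OC(=O)N(C(C)C)C(C)C | intermediate
12 | lithium boronate complex from 11 and 8 | CC(C)C[C@@H](OC(=O)N(C(C)C)C(C)C)[B-]1(OC(C)(C)C(C)(C)O1)c1c(OC)cc(OC)cc1OC.[Li+] | intermediate
13 | 4,4,5,5-tetramethyl-2-[(1R)-3-methyl-1-(2,4,6-trimethoxyphenyl)butyl]-1,3,2-dioxaborolane | CC(C)C[C@@H](B1OC(C)(C)C(C)(C)O1)c1c(OC)cc(OC)cc1OC | intermediate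
14 | (1R,4R)-1-lithio-4-methyl-4-(triethylsilyloxy)hex-5-en-1-yl N,N-diisopropylcarbamate (sparteine-bound) | CC(C)N(C(C)C)C(=O)O[C@H]([Li])CC[C@@](C)(O[Si](CC)(CC)CC)C=C | intermediate
15 | lithium boronate complex from 14 and 13 | CC(C)N(C(C)C)C(=O)O[C@H]([B-]1(OC(C)(C)C(C)(C)O1)[C@H](CC(C)C)c1c(OC)cc(OC)cc1OC)CC[C@@](C)(O[Si](CC)(CC)CC)C=C.[Li+] | intermediate
16 | 2-[(3R,6S,7S)-3,9-dimethyl-3-(triethylsilyloxy)-7-(2,4,6-trimethoxyphenyl)dec-1-en-6-yl]-4,4,5,5-tetramethyl-1,3,2-dioxaborolane | CC(C)C[C@H](c1c(OC)cc(OC)cc1OC)[C@@H](B1OC(C)(C)C(C)(C)O1)CC[C@@](C)(O[Si](CC)(CC)CC)C=C | intermediate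
17 | 3,3-diethoxyprop-1-ene | C=CC(OCC)OCC | starting material
18 | 2,3-dibromo-1,1-diethoxypropane | BrCC(Br)C(OCC)OCC | intermediate
19 | 2-bromo-3,3-diethoxyprop-1-ene | C=C(Br)C(OCC)OCC | intermediate
20 | (3,3-diethoxyprop-1-en-2-yl)lithium | [Li]C(=C)C(OCC)OCC | intermediate
21 | lithium alkenylboronate complex from 20 and 16 | CC(C)C[C@H](c1c(OC)cc(OC)cc1OC)[C@@H]([B-]1(OC(C)(C)C(C)(C)O1)C(=C)C(OCC)OCC)CC[C@@](C)(O[Si](CC)(CC)CC)C=C.[Li+] | intermediate
22 | (3R,6S,7S)-6-(3,3-diethoxyprop-1-en-2-yl)-3,9-dimethyl-7-(2,4,6-trimethoxyphenyl)-3-(triethylsilyloxy)dec-1-ene | CC(C)C[C@H](c1c(OC)cc(OC)cc1OC)[C@@H](C(=C)C(OCC)OCC)CC[C@@](C)(O[Si](CC)(CC)CC)C=C | intermediate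
23 | 3-hydroxy-3-methylbutan-2-one | CC(=O)C(C)(C)O | starting material
24 | 3-methyl-3-(triethylsilyloxy)butan-2-one | CC(=O)C(C)(C)O[Si](CC)(CC)CC | intermediate
25 | lithium enolate of 24 | [Li]OC(=C)C(C)(C)O[Si](CC)(CC)CC | intermediate
26 | 3-methyl-3-(triethylsilyloxy)but-1-en-2-yl trifluoromethanesulfonate | C=C(OS(=O)(=O)C(F)(F)F)C(C)(C)O[Si](CC)(CC)CC | intermediate
27 | (3E,5R,8S,9S)-8-(3,3-diethoxyprop-1-en-2-yl)-5,11-dimethyl-5-(triethylsilyloxy)-2-[2-(triethylsilyloxy)propan-2-yl]-9-(2,4,6-trimethoxyphenyl)dodeca-1,3-diene | CC(C)C[C@H](c1c(OC)cc(OC)cc1OC)[C@@H](C(=C)C(OCC)OCC)CC[C@@](C)(O[Si](CC)(CC)CC)/C=C/C(=C)C(C)(C)O[Si](CC)(CC)CC | intermediate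
28 | (3S,6R,7E)-6,10-dimethyl-2,9-dimethylidene-3-[(1S)-3-methyl-1-(2,4,6-trimethoxyphenyl)butyl]-6,10-bis(triethylsilyloxy)undec-7-enal | CC(C)C[C@H](c1c(OC)cc(OC)cc1OC)[C@@H](C(=C)C=O)CC[C@@](C)(O[Si](CC)(CC)CC)/C=C/C(=C)C(C)(C)O[Si](CC)(CC)CC | intermediate
29 | (1S,4R,5R,10R,9'S)-Diels–Alder adduct (trans-decalin with C6=C7, 10β-CHO, two OTES groups) | CC(C)C[C@H](c1c(OC)cc(OC)cc1OC)[C@@H]1CC[C@@](C)(O[Si](CC)(CC)CC)[C@@H]2C=C(C(C)(C)O[Si](CC)(CC)CC)CC[C@]21C=O | intermediate
30 | hydrazone of 29 | CC(C)C[C@H](c1c(OC)cc(OC)cc1OC)[C@@H]1CC[C@@](C)(O[Si](CC)(CC)CC)[C@@H]2C=C(C(C)(C)O[Si](CC)(CC)CC)CC[C@]21C=NN | intermediate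
31 | (1S,4R,5R,10S,9'S)-diol alkene (C6=C7, 10β-methyl) | CC(C)C[C@H](c1c(OC)cc(OC)cc1OC)[C@@H]1CC[C@@](C)(O)[C@@H]2C=C(C(C)(C)O)CC[C@]21C | intermediate
32 | (1S,4R,5R,7R,10S,9'S)-saturated diol with 2,4,6-trimethoxyphenyl group | CC(C)C[C@H](c1c(OC)cc(OC)cc1OC)[C@@H]1CC[C@@](C)(O)[C@@H]2C[C@H](C(C)(C)O)CC[C@]21C | intermediate
33 | 3,5-dibromo-2,4,6-trimethoxyphenyl analogue of 32 | CC(C)C[C@H](c1c(OC)c(Br)c(OC)c(Br)c1OC)[C@@H]1CC[C@@](C)(O)[C@@H]2C[C@H](C(C)(C)O)CC[C@]21C | intermediate
34 | dilithium dialkoxide bis-aryllithium from 33 | CC(C)C[C@H](c1c(OC)c([Li])c(OC)c([Li])c1OC)[C@@H]1CC[C@@](C)(O[Li])[C@@H]2C[C@H](C(C)(C)O[Li])CC[C@]21C | intermediate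
35 | 3,5-diformyl-2,4,6-trimethoxyphenyl analogue of 32 | CC(C)C[C@H](c1c(OC)c(C=O)c(OC)c(C=O)c1OC)[C@@H]1CC[C@@](C)(O)[C@@H]2C[C@H](C(C)(C)O)CC[C@]21C | intermediate
36 | target | CC(C)C[C@H](c1c(O)c(C=O)c(O)c(C=O)c1O)[C@@H]1CC[C@@](C)(O)[C@@H]2C[C@H](C(C)(C)O)CC[C@]21C | target

**Step count and risks**

Total step count: 19. Longest linear sequence: 13 steps (from 1 through steps 1, 2, 3, 7, 9, 12, 13, 14, 15, 16, 17, 18, 19).

Steps most likely to fail:

Step 7. The sparteine-bound carbenoid may add only slowly and reversibly to the hindered secondary benzylic boronic ester, and the 1,2-shift of the bulky benzylic group may lag behind decomposition of the carbenoid, so that starting boronic ester is recovered or the diastereomeric purity at C1 erodes. The fallback sets out from 5 and 13 and comes back at 16. Carbamate 5 is lithiated as in step 7 (s-BuLi, (+)-sparteine, Et2O, −78 °C) and the carbenoid is trapped with Me3SnCl, with retention, to give the α-stannyl carbamate F1, which is purified. Tin–lithium exchange of F1 with n-BuLi in Et2O at −78 °C without diamine regenerates carbenoid 14 in its smaller and more electrophilic diamine-free form. Addition of 13, then MgBr2·OEt2/MeOH and warming, should give 16 by the same stereospecific 1,2-migration.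

Step 14. The Lewis acid may ionize the two tertiary allylic silyl ethers (at C4 and C11) faster than it promotes cycloaddition, or endo (trans-fusion) and π-facial selectivity may erode. The fallback sets out from 28 and comes back at 31. Both silyl ethers of 28 are removed with TBAF (THF, 0 °C) to give the diol enal F2. The cycloaddition is then run without any Lewis acid in water–MeOH containing LiCl at 40–60 °C, where hydrophobic packing and hydrogen bonding to the formyl group accelerate the reaction and favour the endo transition state, to give the diol aldehyde F3. Huang–Minlon reduction of F3 under the conditions of step 15 then gives 31.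

Step 12. Migratory insertion into the vinyl group next to the quaternary C4 may be slow, so that reduction or hydrolysis of the alkenyl triflate and insertion with the wrong regiochemistry compete. The fallback sets out from 22 and 26 and comes back at 27. Cross-metathesis of the vinyl group of 22 with 2-ethenyl-4,4,5,5-tetramethyl-1,3,2-dioxaborolane (second-generation Hoveyda–Grubbs catalyst RuCl2(H2IMes)(=CH–C6H4-2-OiPr), CH2Cl2, 40 °C; the 1,1-disubstituted alkene should not take part) gives the (E)-alkenylboronate F4. Suzuki–Miyaura coupling of F4 with triflate 26 (Pd(dppf)Cl2, K3PO4, THF–H2O, 50 °C) then gives 27.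

Further compounds
F1 | step 7 | (1R,4R)-4-methyl-4-(triethylsilyloxy)-1-(trimethylstannyl)hex-5-en-1-yl N,N-diisopropylcarbamate | CC(C)N(C(C)C)C(=O)O[C@H]([Sn](C)(C)C)CC[C@@](C)(O[Si](CC)(CC)CC)C=C
F2 | step 14 | (3S,6R,7E)-6,10-dihydroxy-6,10-dimethyl-2,9-dimethylidene-3-[(1S)-3-methyl-1-(2,4,6-trimethoxyphenyl)butyl]undec-7-enal | CC(C)C[C@H](c1c(OC)cc(OC)cc1OC)[C@@H](C(=C)C=O)CC[C@@](C)(O)/C=C/C(=C)C(C)(C)O
F3 | step 14 | (1S,4R,5R,10R,9'S)-diol aldehyde (desilylated analogue of 29) | CC(C)C[C@H](c1c(OC)cc(OC)cc1OC)[C@@H]1CC[C@@](C)(O)[C@@H]2C=C(C(C)(C)O)CC[C@]21C=O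
F4 | step 12 | (E)-alkenylboronate: 2-[(1E,3R,6S,7S)-6-(3,3-diethoxyprop-1-en-2-yl)-3,9-dimethyl-3-(triethylsilyloxy)-7-(2,4,6-trimethoxyphenyl)dec-1-en-1-yl]-4,4,5,5-tetramethyl-1,3,2-dioxaborolane | CC(C)C[C@H](c1c(OC)cc(OC)cc1OC)[C@@H](C(=C)C(OCC)OCC)CC[C@@](C)(O[Si](CC)(CC)CC)/C=C/B1OC(C)(C)C(C)(C)O1
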